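**Retrosynthetic overview**

1. Locants: ring C1 (O-angeloyl), C2 (CH2), C3 (CH-CH3), C4 (CH-OH), C5 (CH2), C6 (CH-side chain); side chain C7 (CH-CH3), C8, C9 (CH-OAc), C10=C11. Target 25 <= ketone 24 (equatorial hydride attack at C4) <= hydroxy ketone 21 (angeloylation of its only free OH, at C1).
2. Key disconnection C2–C3: 21 <= acyclic iodo ketone 18. Enolate carbon C3 displaces iodide from C2 and closes the cyclohexane in a dynamic, regio- and stereoconvergent cycloalkylation.
3. Enabling feature: the C1(O)–C2H2–C3H(CH3)–C4(O) edge of the cyclohexane. C4 can be carried as a ketone, which makes C3 nucleophilic and epimerisable. C2 is an unsubstituted CH2 next to oxygenated C1, so it is a primary halide in the open chain. The C1, C3 and C6 substituents are all equatorial, so chair closure and thermodynamic sink coincide. The axial C4–OH cis to the C3 methyl is what a bulky hydride gives.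
4. 18 <= δ-lactone 9. The lactone carbonyl is C1 and is homologated with LiCH2Cl, which brings C2. Felkin–Anh reduction sets C1. The but-2-ynyl arm (C5, C4, C3, CH3) is hydrated at C4 with help of the C1–OH.
5. Ring order: the temporary δ-lactone (O, C1, C6, C7, C8, C9) comes first. It is built from half-ester 1 (C7), CBS reduction (C9) and trans-alkylation (C6), and is opened in step 4. The cyclohexane is closed in step 10.

Key step: step 10

Remark: half-ester 1 is taken as the commercial (R)-enantiomer, and hydroxy ketone 12 is drawn open-chain although it equilibrates with hemiketal 11.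

**Step 1**
Reactants: 1 methyl hydrogen (R)-3-methylglutarate; 2 2-methylprop-1-enylmagnesium bromide
Product: 4 methyl (3R)-3,7-dimethyl-5-oxooct-6-enoate, via acid chloride 3 (not isolated)
Conditions: (COCl)2, DMF (cat.), CH2Cl2, 0 °C to rt, evaporate; then 2, CuI (10 mol%), THF, −78 °C
Reagents that add atoms: oxalyl chloride, ClC(=O)C(=O)Cl (supplies the chlorine of 3)
Why: Copper-catalysed acylation of a Grignard reagent with an acid chloride (ketone synthesis) is far faster at −78 °C than attack on the methyl ester or on the hindered β,β-disubstituted enone formed, and the C7 stereocentre of 1 is not touched.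

**Step 2**
Reactants: 4 methyl (3R)-3,7-dimethyl-5-oxooct-6-enoate
Product: 6 (4R,6R)-4-methyl-6-(2-methylprop-1-en-1-yl)oxan-2-one, via hydroxy ester 5 (not isolated)
Conditions: (S)-2-methyl-CBS-oxazaborolidine (15 mol%), catecholborane, toluene, −78 °C; aqueous work-up; then PPTS (cat.), toluene, 60 °C
Reagents that add atoms: none
Why: CBS (oxazaborolidine-catalysed) reduction treats the isobutenyl group as the large substituent, so the (S)-catalyst should give the (R)-carbinol C9 under catalyst control, and acid-catalysed lactonisation then locks C7 and C9 in the cis-diequatorial δ-lactone.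

**Step 3**
Reactants: 6 (4R,6R)-4-methyl-6-(2-methylprop-1-en-1-yl)oxan-2-one; 7 1-bromobut-2-yne
Product: 9 (3S,4R,6R)-3-(but-2-yn-1-yl)-4-methyl-6-(2-methylprop-1-en-1-yl)oxan-2-one, via lithium enolate 8 (not isolated)
Conditions: LiN(i-Pr)2, THF, −78 °C; then 7, DMPU, −78 to −40 °C
Reagents that add atoms: none
Why: Lactone enolate alkylation (SN2 on a propargylic bromide) occurs on the enolate face anti to the adjacent C7 methyl group, which sets C6 as the 3,4-trans, all-equatorial lactone that is also the thermodynamic epimer.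

**Step 4**
Reactants: 9 (3S,4R,6R)-3-(but-2-yn-1-yl)-4-methyl-6-(2-methylprop-1-en-1-yl)oxan-2-one; 10 chloroiodomethane
Product: 12 (3S,4R,6R)-3-(but-2-yn-1-yl)-1-chloro-6-hydroxy-4,8-dimethylnon-7-en-2-one, via cyclic hemiketal 11 (not isolated)
Conditions: 10, MeLi·LiBr (slow addition), THF–Et2O, −78 °C; AcOH, −78 °C
Reagents that add atoms: none
Why: Halomethyllithium homologation of a lactone: LiCH2Cl, formed by fast iodine–lithium exchange in the presence of 9, adds once to the carbonyl because the lithium hemiketal survives at −78 °C, so C2 arrives as CH2Cl and C6 is not epimerised.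

**Step 5**
Reactants: 12 (3S,4R,6R)-3-(but-2-yn-1-yl)-1-chloro-6-hydroxy-4,8-dimethylnon-7-en-2-one
Product: 13 (4R,6R,7S)-7-(but-2-yn-1-yl)-9-chloro-2,6-dimethyl-8-oxonon-2-en-4-yl acetate
Conditions: Ac2O, 2,6-lutidine, DMAP (5 mol%), CH2Cl2, 0 °C
Reagents that add atoms: acetic anhydride, CC(=O)OC(C)=O
Why: DMAP-catalysed acetylation takes the secondary allylic C9 hydroxyl of the open tautomer and not the hindered tertiary hemiketal hydroxyl, so the equilibrium drains to the keto acetate and the final C9 ester is in place.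

**Step 6**
Reactants: 13 (4R,6R,7S)-7-(but-2-yn-1-yl)-9-chloro-2,6-dimethyl-8-oxonon-2-en-4-yl acetate
Product: 14 (4R,6R,7S,8S)-7-(but-2-yn-1-yl)-9-chloro-8-hydroxy-2,6-dimethylnon-2-en-4-yl acetate
Conditions: LiBH(s-Bu)3 (L-Selectride, 1.1 equiv), THF, −78 °C; AcOH, −78 °C
Reagents that add atoms: none
Why: Felkin–Anh-controlled ketone reduction: with the branched C7 carbon as the large group perpendicular to the carbonyl and anti to the bulky hydride, which passes the C6 hydrogen, attack should give the (S)-chlorohydrin, i.e. the C1/C6 relationship of the target, while acetate, alkyne and chloride are inert at −78 °C.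

**Step 7**
Reactants: 14 (4R,6R,7S,8S)-7-(but-2-yn-1-yl)-9-chloro-8-hydroxy-2,6-dimethylnon-2-en-4-yl acetate
Product: 16 (4R,6R,7S)-7-[(1S)-2-chloro-1-hydroxyethyl]-2,6-dimethyl-9-oxoundec-2-en-4-yl acetate, via enol ether 15 (not isolated)
Conditions: Ph3PAuNTf2 (2 mol%), THF–H2O (10:1), rt
Reagents that add atoms: water, O
Why: Hydroxyl-assisted alkyne hydration: the monovalent gold catalyst activates the alkyne for 5-exo-dig attack of the C1 hydroxyl on C4, and in situ hydrolysis of enol ether 15 leaves the carbonyl on C4 and not on C3.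

**Step 8**
Reactants: 16 (4R,6R,7S)-7-[(1S)-2-chloro-1-hydroxyethyl]-2,6-dimethyl-9-oxoundec-2-en-4-yl acetate
Product: 17 (4R,6R,7S)-7-[(1S)-2-chloro-1-(triethylsilyloxy)ethyl]-2,6-dimethyl-9-oxoundec-2-en-4-yl acetate
Conditions: Et3SiOTf, 2,6-lutidine, CH2Cl2, −78 °C
Reagents that add atoms: triethylsilyl triflate, CC[Si](CC)(CC)OS(=O)(=O)C(F)(F)F
Why: Silyl ether formation with a silyl triflate and a hindered pyridine base is fast at −78 °C even for this flanked secondary alcohol, and it masks the C1 oxygen so that base cannot later turn the halohydrin into an epoxide.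

**Step 9**
Reactants: 17 (4R,6R,7S)-7-[(1S)-2-chloro-1-(triethylsilyloxy)ethyl]-2,6-dimethyl-9-oxoundec-2-en-4-yl acetate
Product: 18 (4R,6R,7S)-7-[(1S)-2-iodo-1-(triethylsilyloxy)ethyl]-2,6-dimethyl-9-oxoundec-2-en-4-yl acetate
Conditions: NaI (excess), butan-2-one, 80 °C, dark
Reagents that add atoms: sodium iodide, [Na+].[I-]
Why: Finkelstein halide exchange, driven by precipitation of NaCl, turns the sluggish β-oxygenated primary chloride into the softer, more reactive iodide under neutral conditions that leave ketone, silyl ether and acetate alone.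

**Step 10**
Reactants: 18 (4R,6R,7S)-7-[(1S)-2-iodo-1-(triethylsilyloxy)ethyl]-2,6-dimethyl-9-oxoundec-2-en-4-yl acetate
Product: 21 (2R,4R)-2-[(1S,2R,4S)-2-hydroxy-4-methyl-5-oxocyclohexyl]-6-methylhept-5-en-4-yl acetate, via lithium enolate 19 (not isolated), via silyl ether ketone 20 (not isolated)
Conditions: LiN(SiMe3)2 (1.05 equiv), THF–DMPU (10:1), 0.01 M, −78 to 0 °C; then AcOH–H2O added to the flask, rt
Reagents that add atoms: none
Why: LiN(SiMe3)2 converts ketone 18 reversibly into its enolates, and the C3 enolate 19 displaces iodide from the primary carbon C2 in an intramolecular SN2 alkylation (closest known type: base-mediated cycloalkylation of ω-halo ketones to cyclohexanones), after which aqueous acetic acid in the same flask strips the triethylsilyl group and frees only the C1 hydroxyl. The six-membered ring closes in the 6-(enolendo)-exo-tet mode, which the Baldwin rules for enolates allow, through a chair in which the C1 silyloxy group and the C6 side chain are both equatorial. The step is regioconvergent, because the C5 enolate could only form a cyclobutane and therefore returns, through proton exchange with HN(SiMe3)2 and unreacted ketone, to the productive C3 enolate. The one new stereocentre, C3, is secured twice: the favoured Z(O)-enolate places the methyl group equatorial in the chair transition state, and because C3 stays α to the C4 carbonyl any axial epimer drains to the all-equatorial (S)-configured ketone, so enolate geometry and C3 configuration need no prior control. C- over O-alkylation is secured by the soft iodide and the lithium counter-ion, epoxide formation is blocked by the silyl ether on C1, no leaving group sits β to the carbonyl, C6 is β to the ketone and cannot epimerise, and the C9 acetate should be spared because the ketone is the stronger and faster carbon acid and only one equivalent of base is used at or below 0 °C.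

**Step 11**
Reactants: 21 (2R,4R)-2-[(1S,2R,4S)-2-hydroxy-4-methyl-5-oxocyclohexyl]-6-methylhept-5-en-4-yl acetate; 22 angelic acid, (Z)-2-methylbut-2-enoic acid
Product: 24 (1R,2S,5S)-2-[(2R,4R)-4-acetoxy-6-methylhept-5-en-2-yl]-5-methyl-4-oxocyclohexyl (Z)-2-methylbut-2-enoate, via mixed anhydride 23 (not isolated)
Conditions: 22, 2,4,6-trichlorobenzoyl chloride, Et3N, toluene, rt; then 21, 75 °C, no DMAP
Reagents that add atoms: 2,4,6-trichlorobenzoyl chloride, O=C(Cl)c1c(Cl)cc(Cl)cc1Cl (supplies the aroyl part of 23)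
Why: Mixed-anhydride (Yamaguchi-type) esterification without DMAP: the C1 hydroxyl attacks the less hindered angeloyl carbonyl of 23, a protocol known to keep the Z geometry of angelates, and the mild base can only reinforce the equatorial C3 methyl.

**Step 12**
Reactants: 24 (1R,2S,5S)-2-[(2R,4R)-4-acetoxy-6-methylhept-5-en-2-yl]-5-methyl-4-oxocyclohexyl (Z)-2-methylbut-2-enoate
Product: 25 (1R,2S,4R,5S)-2-[(2R,4R)-4-acetoxy-6-methylhept-5-en-2-yl]-4-hydroxy-5-methylcyclohexyl (Z)-2-methylbut-2-enoate (target)
Conditions: LiBH(s-Bu)3 (L-Selectride, 1.05 equiv), THF, −78 °C; AcOH, −78 °C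
Reagents that add atoms: none
Why: Bulky trialkylborohydride reduction of a conformationally fixed 2-methylcyclohexanone: hydride comes from the equatorial direction and should give the axial C4 alcohol cis to the C3 methyl (4R), and one equivalent at −78 °C reduces the ketone much faster than the trisubstituted angelate or the acetate.

**Compound list**

1 | methyl hydrogen (R)-3-methylglutarate | COC(=O)C[C@H](C)CC(=O)O | starting material
2 | 2-methylprop-1-enylmagnesium bromide | CC(C)=C[Mg]Br | starting material
3 | methyl (3S)-5-chloro-3-methyl-5-oxopentanoate (acid chloride) | COC(=O)C[C@H](C)CC(=O)Cl | intermediate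
4 | methyl (3R)-3,7-dimethyl-5-oxooct-6-enoate | COC(=O)C[C@H](C)CC(=O)C=C(C)C | intermediate
5 | methyl (3R,5R)-5-hydroxy-3,7-dimethyloct-6-enoate | COC(=O)C[C@H](C)C[C@@H](O)C=C(C)C | intermediate
6 | (4R,6R)-4-methyl-6-(2-methylprop-1-en-1-yl)oxan-2-one | O=C1C[C@H](C)C[C@H](C=C(C)C)O1 | intermediate
7 | 1-bromobut-2-yne | CC#CCBr | starting material
8 | lithium enolate of lactone 6 | [Li+].[O-]C1=C[C@H](C)C[C@H](C=C(C)C)O1 | intermediate
9 | (3S,4R,6R)-3-(but-2-yn-1-yl)-4-methyl-6-(2-methylprop-1-en-1-yl)oxan-2-one | O=C1[C@@H](CC#CC)[C@H](C)C[C@H](C=C(C)C)O1 | intermediate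
10 | chloroiodomethane | ClCI | starting material
11 | (3S,4R,6R)-3-(but-2-yn-1-yl)-2-(chloromethyl)-4-methyl-6-(2-methylprop-1-en-1-yl)oxan-2-ol (anomeric centre undefined) | OC1(CCl)[C@@H](CC#CC)[C@H](C)C[C@H](C=C(C)C)O1 | intermediate
12 | (3S,4R,6R)-3-(but-2-yn-1-yl)-1-chloro-6-hydroxy-4,8-dimethylnon-7-en-2-one | ClCC(=O)[C@@H](CC#CC)[C@H](C)C[C@@H](O)C=C(C)C | intermediate
13 | (4R,6R,7S)-7-(but-2-yn-1-yl)-9-chloro-2,6-dimethyl-8-oxonon-2-en-4-yl acetate | ClCC(=O)[C@@H](CC#CC)[C@H](C)C[C@H](C=C(C)C)OC(C)=O | intermediate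
14 | (4R,6R,7S,8S)-7-(but-2-yn-1-yl)-9-chloro-8-hydroxy-2,6-dimethylnon-2-en-4-yl acetate | ClC[C@@H](O)[C@@H](CC#CC)[C@H](C)C[C@H](C=C(C)C)OC(C)=O | intermediate
15 | (2R,4R)-2-[(2S,3S,5Z)-2-(chloromethyl)-5-ethylideneoxolan-3-yl]-6-methylhept-5-en-4-yl acetate | C/C=C1\O[C@H](CCl)[C@H]([C@H](C)C[C@H](C=C(C)C)OC(C)=O)C1 | intermediate
16 | (4R,6R,7S)-7-[(1S)-2-chloro-1-hydroxyethyl]-2,6-dimethyl-9-oxoundec-2-en-4-yl acetate | CCC(=O)C[C@H]([C@H](O)CCl)[C@H](C)C[C@H](C=C(C)C)OC(C)=O | intermediate
17 | (4R,6R,7S)-7-[(1S)-2-chloro-1-(triethylsilyloxy)ethyl]-2,6-dimethyl-9-oxoundec-2-en-4-yl acetate | CCC(=O)C[C@H]([C@H](O[Si](CC)(CC)CC)CCl)[C@H](C)C[C@H](C=C(C)C)OC(C)=O | intermediate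
18 | (4R,6R,7S)-7-[(1S)-2-iodo-1-(triethylsilyloxy)ethyl]-2,6-dimethyl-9-oxoundec-2-en-4-yl acetate | CCC(=O)C[C@H]([C@H](O[Si](CC)(CC)CC)CI)[C@H](C)C[C@H](C=C(C)C)OC(C)=O | intermediate
19 | lithium (Z)-enolate of 18 (C3=C4, methyl cis to O) | C/C=C(\[O-])C[C@H]([C@H](O[Si](CC)(CC)CC)CI)[C@H](C)C[C@H](C=C(C)C)OC(C)=O.[Li+] | intermediate
20 | (2R,4R)-6-methyl-2-[(1S,2R,4S)-4-methyl-5-oxo-2-(triethylsilyloxy)cyclohexyl]hept-5-en-4-yl acetate | CC[Si](CC)(CC)O[C@@H]1C[C@H](C)C(=O)C[C@H]1[C@H](C)C[C@H](C=C(C)C)OC(C)=O | intermediate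
21 | (2R,4R)-2-[(1S,2R,4S)-2-hydroxy-4-methyl-5-oxocyclohexyl]-6-methylhept-5-en-4-yl acetate | O[C@@H]1C[C@H](C)C(=O)C[C@H]1[C@H](C)C[C@H](C=C(C)C)OC(C)=O | intermediate
22 | angelic acid, (Z)-2-methylbut-2-enoic acid | C/C=C(/C)C(=O)O | starting material
23 | angelic 2,4,6-trichlorobenzoic anhydride | C/C=C(/C)C(=O)OC(=O)c1c(Cl)cc(Cl)cc1Cl | intermediate
24 | (1R,2S,5S)-2-[(2R,4R)-4-acetoxy-6-methylhept-5-en-2-yl]-5-methyl-4-oxocyclohexyl (Z)-2-methylbut-2-enoate | C/C=C(/C)C(=O)O[C@@H]1C[C@H](C)C(=O)C[C@H]1[C@H](C)C[C@H](C=C(C)C)OC(C)=O | intermediate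
25 | (1R,2S,4R,5S)-2-[(2R,4R)-4-acetoxy-6-methylhept-5-en-2-yl]-4-hydroxy-5-methylcyclohexyl (Z)-2-methylbut-2-enoate | C/C=C(/C)C(=O)O[C@@H]1C[C@H](C)[C@H](O)C[C@H]1[C@H](C)C[C@H](C=C(C)C)OC(C)=O | target

Total step count: 12. Longest linear sequence: 12 steps (from 1).

**Steps most likely to fail**

**Step 10.** SN2 attack at the β-branched, β-oxygenated primary carbon may be slow. O-alkylation, unproductive proton scrambling or attack of the enolate on the acetate could then compete. The fallback sets out from 18, comes back at 20, and forms the same bond at the aldehyde oxidation level under ester-safe conditions.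
- Kornblum-type oxidation of the iodide (AgBF4, DMSO, then Et3N) gives the α-silyloxy keto aldehyde F1.
- Dibenzylammonium trifluoroacetate in toluene then promotes an intramolecular aldol condensation (6-(enolendo)-exo-trig) to the γ-silyloxy 2-methylcyclohex-2-enone F2.
- Conjugate reduction with [(Ph3P)CuH]6, a monovalent copper hydride, followed by protonation gives 20 with the equatorial methyl. The silyl group of 20 is then removed with aqueous acetic acid as in the route.

**Step 7.** Competing 6-endo-dig attack of the hydroxyl would place the carbonyl on C3, and the enol ether may hydrolyse slowly. The fallback sets out from 14, comes back at 16, and fixes the regiochemistry with a silicon tether.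
- (HMe2Si)2NH converts 14 into the dimethylsilyl ether F3.
- Pt2[(CH2=CHSiMe2)2O]3, a zerovalent platinum catalyst, effects intramolecular exo-dig syn-hydrosilylation to the cyclic vinylsiloxane F4, with silicon bound to C4.
- Tamao–Fleming oxidation (KF, KHCO3, H2O2, THF–MeOH) turns the C4–Si bond into the C4 carbonyl and releases the C1 hydroxyl, giving 16.

**Step 4.** The carbenoid may enolise the hindered lactone, decompose before it adds, or add twice. The fallback sets out from 9, comes back at 12, and replaces the carbenoid by a stabilised ylide.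
- Dimethylsulfoxonium methylide (from Me3S(O)I and KOt-Bu, THF) opens the lactone by acylation to the β-keto sulfoxonium ylide F5.
- One equivalent of HCl in THF converts F5 into chloromethyl ketone 12 by protonation and chloride displacement at the ylide carbon.

**Further compounds**

F1 | step 10 | (4R,6R,7S)-2,6-dimethyl-9-oxo-7-[(1S)-2-oxo-1-(triethylsilyloxy)ethyl]undec-2-en-4-yl acetate | CCC(=O)C[C@H]([C@H](O[Si](CC)(CC)CC)C=O)[C@H](C)C[C@H](C=C(C)C)OC(C)=O
F2 | step 10 | 2-methylcyclohex-2-enone with triethylsilyloxy at C1 and the acetoxy side chain at C6, C1, C6, C7 and C9 configured as in 18 | CC[Si](CC)(CC)O[C@@H]1C=C(C)C(=O)C[C@H]1[C@H](C)C[C@H](C=C(C)C)OC(C)=O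
F3 | step 7 | dimethylsilyl ether of chlorohydrin 14 | ClC[C@@H](O[SiH](C)C)[C@@H](CC#CC)[C@H](C)C[C@H](C=C(C)C)OC(C)=O
F4 | step 7 | 2,2-dimethyl-1,2-oxasilinane with (E)-ethylidene at the carbon next to silicon (C4), chloromethyl at C1 and the acetoxy side chain at C6, stereocentres as in 14 | C/C=C1/[Si](C)(C)O[C@H](CCl)[C@H]([C@H](C)C[C@H](C=C(C)C)OC(C)=O)C1
F5 | step 4 | (3S,4R,6R)-3-(but-2-yn-1-yl)-1-(dimethyloxosulfaniumyl)-6-hydroxy-4,8-dimethylnon-7-en-2-one ylide (β-keto sulfoxonium ylide) | CS(C)(=O)=CC(=O)[C@@H](CC#CC)[C@H](C)C[C@@H](O)C=C(C)C
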